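**Retrosynthetic overview**
1. Last step: global O-demethylation of a heptamethyl ether (seven ArOMe to ArOH).
2. Both nine-carbon ketone arms are cut at C7–C8 and made together by a two-directional cross-metathesis of a diallyl biaryl with an aryl heptenyl ketone, followed by hydrogenation.
3. The unsymmetrical biaryl bond is made with no halide or boron handle, by anodic dehydrogenative phenol–arene cross-coupling of eugenol with methyl eugenol (key step).
4. The ketone partner comes from 2,6-dimethoxybenzoyl chloride and hept-6-enylmagnesium bromide.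
5. No ring is constructed: all four benzene rings are bought intact. Ring A and ring B are joined first; the two terminal resorcinol rings are attached last, both at once.

Assumption: the target has no stereocentre, and its biaryl axis carries only two ortho substituents (OH and alkyl) and rotates freely, so the compound is treated as achiral and no stereocontrol is needed.

**Route**

Step 1
Reactants: 1 eugenol (2-methoxy-4-(prop-2-en-1-yl)phenol); 2 methyl eugenol (1,2-dimethoxy-4-(prop-2-en-1-yl)benzene, 3 equiv)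
Product: 3 3,4',5'-trimethoxy-2',5-di(prop-2-en-1-yl)-[1,1'-biphenyl]-2-ol
Conditions: boron-doped diamond anode, Ni cathode, undivided cell, constant current 2.8 mA cm−2, 2.0 F mol−1, [Et3NMe]O3SOMe (0.09 M), HFIP/MeOH (18 vol%), 50 °C
Reagents that add atoms: none
Why: Anodic dehydrogenative phenol–arene cross-coupling: the more easily oxidised phenol 1, with its para position blocked, is captured at its free ortho carbon by excess arene 2 at its most nucleophilic site (para to OMe, ortho to allyl, where 4-alkylveratroles undergo oxidative biaryl coupling), HFIP hydrogen bonding suppresses homocoupling and over-oxidation, and the non-conjugated allyl groups are spectators as in the classical oxidative dimerisation of eugenol; no stereocentre is formed.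

Step 2
Reactants: 4 7-bromohept-1-ene; 5 2,6-dimethoxybenzoyl chloride
Product: 7 1-(2,6-dimethoxyphenyl)oct-7-en-1-one, via hept-6-en-1-ylmagnesium bromide 6 (not isolated)
Conditions: Mg turnings, THF, rt to 40 °C; then 5, Fe(acac)3 (3 mol%), THF, −78 °C
Reagents that add atoms: none
Why: Grignard formation followed by Fe(acac)3-catalysed acylation of the acid chloride, which outpaces carbonyl addition at −78 °C, and the di-ortho-substituted ketone is too hindered to add a second equivalent.

Step 3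
Reactants: 3 3,4',5'-trimethoxy-2',5-di(prop-2-en-1-yl)-[1,1'-biphenyl]-2-ol; 7 1-(2,6-dimethoxyphenyl)oct-7-en-1-one (6 equiv)
Product: 8 (7E)-1-(2,6-dimethoxyphenyl)-9-{2'-[(2E)-9-(2,6-dimethoxyphenyl)-9-oxonon-2-en-1-yl]-6-hydroxy-4',5,5'-trimethoxy-[1,1'-biphenyl]-3-yl}non-7-en-1-one (E/Z mixture, drawn E,E, carried forward as such)
Conditions: second-generation Hoveyda–Grubbs catalyst RuCl2(H2IMes)(=CH-C6H4-2-OiPr) (2 × 5 mol%), 1,4-benzoquinone (10 mol%), CH2Cl2, 40 °C, argon sparge
Reagents that add atoms: none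
Why: Two-directional olefin cross-metathesis of two unhindered terminal alkenes driven by excess 7 and loss of ethene, with ring closure between the two allyl arms impossible (it would need a nine-membered metacyclophane), benzoquinone suppressing allyl-to-propenyl isomerisation and the free phenol tolerated by the Ru carbene; alkene geometry is irrelevant because it is erased in step 4.

Step 4
Reactants: 8 the bis-alkene from step 3
Product: 9 1-(2,6-dimethoxyphenyl)-9-{2'-[9-(2,6-dimethoxyphenyl)-9-oxononyl]-6-hydroxy-4',5,5'-trimethoxy-[1,1'-biphenyl]-3-yl}nonan-1-one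
Conditions: H2 (1 atm), 10% Pd/C, EtOAc, rt
Reagents that add atoms: none
Why: Heterogeneous catalytic hydrogenation saturates both disubstituted alkenes, while the twisted, di-ortho-substituted aryl ketones and the aryl methyl ethers are inert under these mild conditions.

Step 5
Reactants: 9 the saturated heptamethyl ether from step 4
Product: 10 1-(2,6-dihydroxyphenyl)-9-{2'-[9-(2,6-dihydroxyphenyl)-9-oxononyl]-4',5,5',6-tetrahydroxy-[1,1'-biphenyl]-3-yl}nonan-1-one (target)
Conditions: BBr3 (14 equiv), CH2Cl2, −78 °C to rt, 16 h; then degassed MeOH/H2O, 0 °C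
Reagents that add atoms: none
Why: Lewis-acid cleavage of aryl methyl ethers with BBr3, in which the four methoxy groups ortho to the ketones go first by chelation and the three catechol-type ethers follow, while the ketones, alkyl chains and biaryl bond are untouched; degassed work-up protects the catechols from air oxidation.

**Compound list**
1 | eugenol, 2-methoxy-4-(prop-2-en-1-yl)phenol | C=CCc1ccc(O)c(OC)c1 | starting material
2 | methyl eugenol, 1,2-dimethoxy-4-(prop-2-en-1-yl)benzene | C=CCc1ccc(OC)c(OC)c1 | starting material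
3 | 3,4',5'-trimethoxy-2',5-di(prop-2-en-1-yl)-[1,1'-biphenyl]-2-ol | C=CCc1cc(OC)c(O)c(-c2cc(OC)c(OC)cc2CC=C)c1 | intermediate
4 | 7-bromohept-1-ene | C=CCCCCCBr | starting material
5 | 2,6-dimethoxybenzoyl chloride | COc1cccc(OC)c1C(Cl)=O | starting material
6 | hept-6-en-1-ylmagnesium bromide | C=CCCCCC[Mg]Br | intermediate (not isolated)
7 | 1-(2,6-dimethoxyphenyl)oct-7-en-1-one | C=CCCCCCC(=O)c1c(OC)cccc1OC | intermediate
8 | (7E)-1-(2,6-dimethoxyphenyl)-9-{2'-[(2E)-9-(2,6-dimethoxyphenyl)-9-oxonon-2-en-1-yl]-6-hydroxy-4',5,5'-trimethoxy-[1,1'-biphenyl]-3-yl}non-7-en-1-one | COc1cccc(OC)c1C(=O)CCCCC/C=C/Cc1cc(OC)c(O)c(-c2cc(OC)c(OC)cc2C/C=C/CCCCCC(=O)c2c(OC)cccc2OC)c1 | intermediate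
9 | 1-(2,6-dimethoxyphenyl)-9-{2'-[9-(2,6-dimethoxyphenyl)-9-oxononyl]-6-hydroxy-4',5,5'-trimethoxy-[1,1'-biphenyl]-3-yl}nonan-1-one | COc1cccc(OC)c1C(=O)CCCCCCCCc1cc(OC)c(O)c(-c2cc(OC)c(OC)cc2CCCCCCCCC(=O)c2c(OC)cccc2OC)c1 | intermediate
10 | 1-(2,6-dihydroxyphenyl)-9-{2'-[9-(2,6-dihydroxyphenyl)-9-oxononyl]-4',5,5',6-tetrahydroxy-[1,1'-biphenyl]-3-yl}nonan-1-one | O=C(CCCCCCCCc1cc(O)c(O)c(-c2cc(O)c(O)cc2CCCCCCCCC(=O)c2c(O)cccc2O)c1)c1c(O)cccc1O | target

**Totals**
Total step count: 5. Longest linear sequence: 4 steps (steps 1, 3, 4, 5 from eugenol; equally steps 2, 3, 4, 5 from 7-bromohept-1-ene).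

**Three steps most likely to fail, with fallbacks**

Step 1 (anodic cross-coupling). The risks are homocoupling of 1 to dehydrodieugenol, over-oxidation of the electron-rich product, and side reactions at the allylic/benzylic positions. The fallback sets out from 2 and 1 and comes back at 3 by a conventional cross-coupling. Ring bromination of 2 (NBS, MeCN, 0 °C; para to OMe, ortho to allyl) gives 1-bromo-4,5-dimethoxy-2-(prop-2-en-1-yl)benzene F1. Miyaura borylation (B2pin2, Pd(dppf)Cl2, KOAc, dioxane, 80 °C) gives 2-[4,5-dimethoxy-2-(prop-2-en-1-yl)phenyl]-4,4,5,5-tetramethyl-1,3,2-dioxaborolane F2. Ortho-iodination of 1 (NIS, cat. TsOH, MeCN, 0 °C) gives 2-iodo-6-methoxy-4-(prop-2-en-1-yl)phenol F3. Suzuki–Miyaura coupling of F2 with F3 (Pd(dppf)Cl2, K3PO4, dioxane/H2O, 70 °C) gives 3.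

Step 3 (double cross-metathesis). The risks are stalling at the mono-adduct, allyl-to-propenyl isomerisation, and statistical mixtures. The fallback sets out from 3 and comes back at 9, skipping 8 and the hydrogenation, by sp3–sp3 coupling and a two-directional ketone synthesis.
- Hydroboration of 3 with 9-BBN dimer (THF, 0 °C to rt; 3.3 equiv of B–H, one consumed by the phenol, whose borinate is hydrolysed in the aqueous coupling medium) gives 3,4',5'-trimethoxy-2',5-bis[3-(9-borabicyclo[3.3.1]nonan-9-yl)propyl]-[1,1'-biphenyl]-2-ol F4, used in solution.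
- Commercial 6-bromohexanoyl chloride and MeNHOMe·HCl (pyridine, CH2Cl2, 0 °C) give 6-bromo-N-methoxy-N-methylhexanamide F5.
- Alkyl–alkyl Suzuki–Miyaura coupling of F4 with F5 (Pd(OAc)2, PCy3, K3PO4·H2O, THF, rt) gives 9,9'-(6-hydroxy-4',5,5'-trimethoxy-[1,1'-biphenyl]-2',3-diyl)bis(N-methoxy-N-methylnonanamide) F6.
- 1,3-Dimethoxybenzene and n-BuLi (THF, 0 °C to rt) give 2,6-dimethoxyphenyllithium F7, which (3.5 equiv, THF, −78 to 0 °C, aqueous NH4Cl quench) adds once to each Weinreb amide of F6 to give 9.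

Step 5 (seven-fold demethylation). The risks are incomplete cleavage giving mixtures of partial ethers, and air oxidation of the polycatechol during a long reaction. The fallback sets out from 7 (together with 3) and comes back at 10. It moves the four ketone-flanking demethylations onto the small fragment, so that the last step only has to cleave three ethers.
- BBr3 (CH2Cl2, −78 to 0 °C; isolated terminal alkenes survive these conditions) converts 7 into 1-(2,6-dihydroxyphenyl)oct-7-en-1-one F8.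
- Cross-metathesis of 3 with F8 under the step 3 conditions gives (7E)-1-(2,6-dihydroxyphenyl)-9-{2'-[(2E)-9-(2,6-dihydroxyphenyl)-9-oxonon-2-en-1-yl]-6-hydroxy-4',5,5'-trimethoxy-[1,1'-biphenyl]-3-yl}non-7-en-1-one F9.
- Hydrogenation (H2, 10% Pd/C, EtOAc) gives 1-(2,6-dihydroxyphenyl)-9-{2'-[9-(2,6-dihydroxyphenyl)-9-oxononyl]-6-hydroxy-4',5,5'-trimethoxy-[1,1'-biphenyl]-3-yl}nonan-1-one F10.
- Short BBr3 treatment (6 equiv, CH2Cl2, −78 to 0 °C) cleaves the three remaining methyl ethers to give 10.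

**Further compounds**
F1 | step 1 | 1-bromo-4,5-dimethoxy-2-(prop-2-en-1-yl)benzene | C=CCc1cc(OC)c(OC)cc1Br
F2 | step 1 | 2-[4,5-dimethoxy-2-(prop-2-en-1-yl)phenyl]-4,4,5,5-tetramethyl-1,3,2-dioxaborolane | C=CCc1cc(OC)c(OC)cc1B1OC(C)(C)C(C)(C)O1
F3 | step 1 | 2-iodo-6-methoxy-4-(prop-2-en-1-yl)phenol | C=CCc1cc(I)c(O)c(OC)c1
F4 | step 3 | 3,4',5'-trimethoxy-2',5-bis[3-(9-borabicyclo[3.3.1]nonan-9-yl)propyl]-[1,1'-biphenyl]-2-ol | COc1cc(CCCB2C3CCCC2CCC3)cc(-c2cc(OC)c(OC)cc2CCCB2C3CCCC2CCC3)c1O
F5 | step 3 | 6-bromo-N-methoxy-N-methylhexanamide | CON(C)C(=O)CCCCCBr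
F6 | step 3 | 9,9'-(6-hydroxy-4',5,5'-trimethoxy-[1,1'-biphenyl]-2',3-diyl)bis(N-methoxy-N-methylnonanamide) | CON(C)C(=O)CCCCCCCCc1cc(OC)c(O)c(-c2cc(OC)c(OC)cc2CCCCCCCCC(=O)N(C)OC)c1
F7 | step 3 | 2,6-dimethoxyphenyllithium | COc1cccc(OC)c1[Li]
F8 | step 5 | 1-(2,6-dihydroxyphenyl)oct-7-en-1-one | C=CCCCCCC(=O)c1c(O)cccc1O
F9 | step 5 | (7E)-1-(2,6-dihydroxyphenyl)-9-{2'-[(2E)-9-(2,6-dihydroxyphenyl)-9-oxonon-2-en-1-yl]-6-hydroxy-4',5,5'-trimethoxy-[1,1'-biphenyl]-3-yl}non-7-en-1-one | O=C(CCCCC/C=C/Cc1cc(OC)c(O)c(-c2cc(OC)c(OC)cc2C/C=C/CCCCCC(=O)c2c(O)cccc2O)c1)c1c(O)cccc1O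
F10 | step 5 | 1-(2,6-dihydroxyphenyl)-9-{2'-[9-(2,6-dihydroxyphenyl)-9-oxononyl]-6-hydroxy-4',5,5'-trimethoxy-[1,1'-biphenyl]-3-yl}nonan-1-one | O=C(CCCCCCCCc1cc(OC)c(O)c(-c2cc(OC)c(OC)cc2CCCCCCCCC(=O)c2c(O)cccc2O)c1)c1c(O)cccc1O
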